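The runs stem from a simulated flask with made-up constants; scatter was added.

- Theta's solid substrate read 0 % at 1.00 min, so my ledger for this limiting reagent held two entries there: 47.0 % as target and 53.0 % as dissolved pool, meaning charge minus solid minus target.

| flask | solid substrate | reagent | temperature | remark | time |
|---|---|---|---|---|---|
| theta | 0.044 M | 0.352 M | 35 °C | run made earlier |  |
| epsilon | 0.18 M | 0.352 M | 57 °C | run made earlier |  |
| gamma | 0.088 M | 0.18 M | 35 °C | run made earlier |  |
| oak | 0.088 M | 0.352 M | 65 °C |  | 2.0 min |
| ash | 0.088 M | 0.352 M | 25 °C |  | 6.0 min |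

- theta (time / min: target / %, solid substrate / %): 0.333: 11.4, 39.5; 0.667: 30.9, 2.1; 1.00: 47.0, 0; 1.33: 59.0, 0; 1.50: 61.7, 0.8; 2.00: 70.4, 0.1; 2.50: 76.4, 0
- epsilon (time / s: target / %, solid substrate / %): 10.0: 5.0, 90.9; 12.0: 6.9, 89.2; 20.0: 14.1, 82.1; 25.0: 18.6, 77.6; 30.0: 22.6, 71.7; 40.0: 31.9, 63.6; 50.0: 40.0, 55.2
- gamma (time / min: target / %, solid substrate / %): 0.417: 7.7, 65.4; 0.833: 20.9, 42.7; 1.33: 38.0, 20.8; 2.00: 60.7, 0; 2.50: 71.4, 0.5

(scatter of a reading: 0.5 percentage points)

- which of the two ends with the higher amount of target, in percent of the solid substrate charged ("neither" if they lie within 2 percentage points) (oak / ash / neither)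
- target at the end, in percent of the solid substrate charged, oak
- target at the end, in percent of the solid substrate charged, ash

- solid, in amounts per volume of the solution: solid substrate
- at the start none of the solid substrate is in solution
- what has only dissolved of solid substrate counts as not reacted

- By 2.50 min theta's pool entry stood at 23.6 %. Read as first order, that gave a pool half-life of 1.29 min at 35 °C.
- Epsilon's ledger showed a small pool of about 4.45 %, fed by solid at 0.0964 M min⁻¹. Target's rise against that pool gave a half-life of 3.53 s at 57 °C.
- I drew a straight line through the logarithms of these half-lives against temperature. That gave my carried quantity, the time in which the dissolved pool halves at oak's temperature, 1.15 s, and 5.22 min for ash.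
- For ash I counted 1.15 half-lives from the start, which booked 54.9 % as target.
- For oak, epsilon's feed emptied the solid in 54.8 s, leaving 56.8 half-lives, so I booked 100 % as target.
- The forecast said oak, with 98 % for oak and 72 % for ash, higher than my ash figure; its grounds differed from mine: “so it looks second order in dissolved substrate”.
- The flasks gave oak as the higher, with 97.0 % in oak and 58.2 % in ash.

    starting material → target (k = 0.00668 s⁻¹, Ea = 94.0 kJ mol⁻¹)
    starting material ⇌ intermediate (K = 0.740, k = 0.0125 s⁻¹, Ea = 82.0 kJ mol⁻¹, ΔH = −29.0 kJ mol⁻¹)
    reagent + intermediate → side product (k = 0.0144 M⁻¹ s⁻¹, Ea = 63.0 kJ mol⁻¹)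
    solid substrate ⇌ starting material, rate k4*(cs4 - [starting material]) while solid is left; crystals form when [starting material] > cs4 (solubility = 33.0 mM, k = 0.0590 s⁻¹)
    (constants at 25 °C)

- Ash's books at 6.00 min held 22.7 % side product, 10.7 % starting material and 8.39 % intermediate beside its target. For oak read at 50 s, feed times lifetime with 1.15 s gave a pool of 3.02 %; that flask held 2.37 % starting material and 0.492 % intermediate, its solid reading 0 % earlier than my 54.8 s. The 8.70 half-lives to 1.00 min reckoned that flask's starting material down to 0.00572 %, but oak held more than that, 0.0148 %. The neighbour's target stood at 94.2 %, and oak closed at 97.0 %.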